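**Retrosynthetic overview** (butenolide numbering: O1, C2 = lactone C=O, C3 bears Me, C4 bears CO2H, C5 = stereocentre, R)
1. Target 15 ← tert-butyl ester 14 by acidolysis.
2. 14 ← chloro-oxirane 7 (C4–C5 unit) + phosphonium carboxylate betaine 11 (O1–C2–C3 unit) in one flask: O1–C5 by SN2 opening of the oxirane with inversion, then C3=C4 by intramolecular Wittig closure.
3. Enabling feature: the strained oxirane of 7, whose carbon destined to become C4 carries both Cl and CO2tBu. It is a configurationally fixed mask of the racemisation-prone 3-halo-2-oxo ester and releases the C4 ketone only once O1 is bonded to C5; the P+–C3–H of 11 then needs only bicarbonate.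
4. 7 ← (3S)-dichlorohydrin 6 ← CBS reduction of dichloro keto ester 5 ← β-keto ester 4 ← acid 2 ← hydroxy acid 1; 11 ← 2-bromopropanoic acid 8 + PPh3 9.
5. Ring order: oxirane (step 5, temporary), then the butenolide, the only ring of the target (step 7).

Key step: step 7

Remark: 14-hydroxytetradecanoic acid (1) is taken as commercially available; the descriptor at C5 of the target works out as (R) (O1 > C4 > chain > H).

**Step 1**
Reactants: 1 14-hydroxytetradecanoic acid
Product: 2 14-acetoxytetradecanoic acid
Conditions: Ac2O (1.5 equiv), pyridine, DMAP (cat.), CH2Cl2, 0 °C → rt; then H2O/THF, rt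
Reagents that add atoms: acetic anhydride, CC(=O)OC(C)=O
Why: DMAP-catalysed O-acetylation of the primary alcohol; any mixed anhydride at the carboxyl group should be hydrolysed in the aqueous stage.

**Step 2**
Reactants: 2 14-acetoxytetradecanoic acid; 3 potassium 3-tert-butoxy-3-oxopropanoate
Product: 4 tert-butyl 16-acetoxy-3-oxohexadecanoate
Conditions: CDI (1.1 equiv), THF, rt; then 3 (1.5 equiv), MgCl2 (1.5 equiv), Et3N (2 equiv), THF, rt → 45 °C; 10% citric acid work-up
Reagents that add atoms: none
Why: Masamune–Brooks C-acylation, in which the acyl imidazolide of 2 acylates the magnesium enolate of the malonate half-ester and decarboxylation gives the β-keto ester without touching the primary acetate.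

**Step 3**
Reactants: 4 tert-butyl 16-acetoxy-3-oxohexadecanoate
Product: 5 tert-butyl 16-acetoxy-2,2-dichloro-3-oxohexadecanoate
Conditions: SO2Cl2 (2.3 equiv), CH2Cl2, 0 °C → rt, N2 sweep
Reagents that add atoms: sulfuryl chloride, O=S(=O)(Cl)Cl
Why: Electrophilic α,α-dichlorination of the β-keto ester enol, C-2 being the only doubly activated position; the gas sweep removes HCl to protect the tert-butyl ester.

**Step 4**
Reactants: 5 tert-butyl 16-acetoxy-2,2-dichloro-3-oxohexadecanoate
Product: 6 tert-butyl (3S)-16-acetoxy-2,2-dichloro-3-hydroxyhexadecanoate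
Conditions: (R)-Me-CBS oxazaborolidine (0.2 equiv), catecholborane (1.5 equiv), toluene, −78 → −40 °C; MeOH quench, pH 7 buffer
Reagents that add atoms: none
Why: Corey–Bakshi–Shibata reduction in which, by analogy with trichloromethyl ketones, the CCl2CO2tBu group acts as the large substituent and the n-alkyl chain as the small one, so the (R)-catalyst should deliver the (3S)-carbinol; both esters are inert to catecholborane at this temperature.

**Step 5**
Reactants: 6 tert-butyl (3S)-16-acetoxy-2,2-dichloro-3-hydroxyhexadecanoate
Product: 7 tert-butyl (3S)-3-(13-acetoxytridecyl)-2-chlorooxirane-2-carboxylate (both C-2 epimers)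
Conditions: KHMDS (1.02 equiv), THF, −78 °C, 30 min; pH 7 phosphate buffer at −78 °C; used crude
Reagents that add atoms: none
Why: Second half of a Darzens condensation, an intramolecular SN2 (3-exo-tet) of the potassium alkoxide on one C–Cl with retention at the carbinol carbon (its C–O bond is not touched); low temperature should let ring closure outrun retro-aldol cleavage, and both C-2 epimers are usable because C-2 becomes sp2 in step 7.

**Step 6**
Reactants: 8 2-bromopropanoic acid (racemic); 9 triphenylphosphine
Product: 11 2-(triphenylphosphonio)propanoate (inner salt), via (1-carboxyethyl)triphenylphosphonium bromide 10 (not isolated)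
Conditions: 8 (1.05 equiv), MeCN, 60 °C, 16 h; evaporate; then NaOH (1.0 M aq, 1.05 equiv), CH2Cl2/H2O, 0 °C; dry and concentrate below 20 °C
Reagents that add atoms: none
Why: SN2 quaternisation of the phosphine by the α-bromo acid, then neutralisation of the carboxylic acid (far more acidic than the P+–C–H) to a phosphonium carboxylate betaine of a known type, kept cold to avoid decarboxylation.

**Step 7**
Reactants: 7 tert-butyl (3S)-3-(13-acetoxytridecyl)-2-chlorooxirane-2-carboxylate; 11 2-(triphenylphosphonio)propanoate
Product: 14 tert-butyl (2R)-2-(13-acetoxytridecyl)-4-methyl-5-oxo-2,5-dihydrofuran-3-carboxylate, via keto ester phosphonium chloride 12 (not isolated), via keto ester ylide 13 (not isolated)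
Conditions: 11 (1.5 equiv), NaHCO3 (powder, 3 equiv), 4 Å MS, MeCN/CH2Cl2 (4:1), 0 °C → rt; pH 7 buffer
Reagents that add atoms: none
Why: Proposed new method: the carboxylate oxygen of 11 should open the strained oxirane of 7 at C-3 by SN2 (inversion, (3S) → (R) at the future C5, forming O1–C5), the resulting 2-chloro alkoxide expels chloride to unmask the C4 ketone (12), bicarbonate deprotonates the now ester-activated P+–C–H to ylide 13, and an intramolecular Wittig reaction (5-exo-trig attack of the ylide carbon on the ketone, then loss of Ph3P=O) forms C3=C4 and closes the butenolide. The closest known reaction types are the opening of α-chloroglycidic esters at C-3 by sulfur, nitrogen and halide nucleophiles to give 3-substituted 2-oxo esters, and the one-pot O-alkylation/intramolecular Wittig or HWE synthesis of butenolides from α-halo ketones. The only stereocentre (C5) is controlled by the configuration of the oxirane carbon of 7 through stereospecific inversion; the ring closure creates no stereocentre. The step needs attack at C-3 and not at the fully substituted C-2, which sterics and the push–pull assistance of chloride loss should secure. It also needs the α-position of the transient α-keto ester to keep its configuration: the phosphonium C–H (pKa about 9) is far more acidic than C5–H, so bicarbonate-strength base suffices and the Wittig closure should outrun enolisation.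

**Step 8**
Reactants: 14 tert-butyl (2R)-2-(13-acetoxytridecyl)-4-methyl-5-oxo-2,5-dihydrofuran-3-carboxylate
Product: 15 (2R)-2-(13-acetoxytridecyl)-4-methyl-5-oxo-2,5-dihydrofuran-3-carboxylic acid (target)
Conditions: TFA/CH2Cl2 (1:4), 0 °C → rt; evaporate, crystallise
Reagents that add atoms: none
Why: Acidolysis of the tert-butyl ester (E1 loss of isobutene), which should leave the primary acetate, the lactone and the C5 stereocentre untouched.

**Compound list**
1 | 14-hydroxytetradecanoic acid | OCCCCCCCCCCCCCC(=O)O | starting material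
2 | 14-acetoxytetradecanoic acid | CC(=O)OCCCCCCCCCCCCCC(=O)O | intermediate
3 | potassium 3-tert-butoxy-3-oxopropanoate | CC(C)(C)OC(=O)CC(=O)[O-].[K+] | starting material
4 | tert-butyl 16-acetoxy-3-oxohexadecanoate | CC(=O)OCCCCCCCCCCCCCC(=O)CC(=O)OC(C)(C)C | intermediate
5 | tert-butyl 16-acetoxy-2,2-dichloro-3-oxohexadecanoate | CC(=O)OCCCCCCCCCCCCCC(=O)C(Cl)(Cl)C(=O)OC(C)(C)C | intermediate
6 | tert-butyl (3S)-16-acetoxy-2,2-dichloro-3-hydroxyhexadecanoate | CC(=O)OCCCCCCCCCCCCC[C@H](O)C(Cl)(Cl)C(=O)OC(C)(C)C | intermediate
7 | tert-butyl (3S)-3-(13-acetoxytridecyl)-2-chlorooxirane-2-carboxylate (both C-2 epimers) | CC(=O)OCCCCCCCCCCCCC[C@@H]1OC1(Cl)C(=O)OC(C)(C)C | intermediate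
8 | 2-bromopropanoic acid (racemic) | CC(Br)C(=O)O | starting material
9 | triphenylphosphine | c1ccc(cc1)P(c1ccccc1)c1ccccc1 | starting material
10 | (1-carboxyethyl)triphenylphosphonium bromide | CC(C(=O)O)[P+](c1ccccc1)(c1ccccc1)c1ccccc1.[Br-] | intermediate
11 | 2-(triphenylphosphonio)propanoate (inner salt) | CC(C(=O)[O-])[P+](c1ccccc1)(c1ccccc1)c1ccccc1 | intermediate
12 | tert-butyl (3R)-16-acetoxy-2-oxo-3-{[2-(triphenylphosphonio)propanoyl]oxy}hexadecanoate chloride | CC(=O)OCCCCCCCCCCCCC[C@@H](OC(=O)C(C)[P+](c1ccccc1)(c1ccccc1)c1ccccc1)C(=O)C(=O)OC(C)(C)C.[Cl-] | intermediate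
13 | tert-butyl (3R)-16-acetoxy-2-oxo-3-{[2-(triphenylphosphoranylidene)propanoyl]oxy}hexadecanoate | CC(=O)OCCCCCCCCCCCCC[C@@H](OC(=O)C(C)=P(c1ccccc1)(c1ccccc1)c1ccccc1)C(=O)C(=O)OC(C)(C)C | intermediate
14 | tert-butyl (2R)-2-(13-acetoxytridecyl)-4-methyl-5-oxo-2,5-dihydrofuran-3-carboxylate | CC(=O)OCCCCCCCCCCCCC[C@H]1OC(=O)C(C)=C1C(=O)OC(C)(C)C | intermediate
15 | (2R)-2-(13-acetoxytridecyl)-4-methyl-5-oxo-2,5-dihydrofuran-3-carboxylic acid | CC(=O)OCCCCCCCCCCCCC[C@H]1OC(=O)C(C)=C1C(=O)O | target

**Total step count:** 8
**Longest linear sequence:** 7 steps (1, 2, 3, 4, 5, 7, 8)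

**Steps most likely to fail**

Step 7 (proposed new method). Configuration at C5 may erode, either by chloride re-opening the oxirane (double inversion) or by enolisation of the transient α-keto ester; the zwitterionic carboxylate may also attack too slowly, or the betaine may decarboxylate first. The fallback uses known chemistry, sets out from 2 and rejoins the route at 13.
- Acid 2 is reduced chemoselectively at the carboxyl group (BH3·SMe2, THF, 0 °C) to 14-hydroxytetradecyl acetate F1, which is oxidised (Dess–Martin periodinane, CH2Cl2) to 14-oxotetradecyl acetate F2.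
- A catalytic asymmetric aldol addition of tert-butyl diazoacetate to F2 (dinuclear ProPhenol–magnesium catalyst, THF, −20 °C, ligand enantiomer chosen for the 3R alcohol) should give tert-butyl (3R)-16-acetoxy-2-diazo-3-hydroxyhexadecanoate F3. Here the future ring oxygen is already on C5 with the required configuration and is never displaced.
- F3 is acylated with 2-bromopropanoyl bromide (pyridine, CH2Cl2, −20 °C) to tert-butyl (3R)-16-acetoxy-3-[(2-bromopropanoyl)oxy]-2-diazohexadecanoate F4.
- The diazo group is oxidised to the ketone with dimethyldioxirane (acetone, 0 °C) to give tert-butyl (3R)-16-acetoxy-3-[(2-bromopropanoyl)oxy]-2-oxohexadecanoate F5.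
- Triphenylphosphine (MeCN, 25–40 °C) quaternises the α-bromo ester to tert-butyl (3R)-16-acetoxy-2-oxo-3-{[2-(triphenylphosphonio)propanoyl]oxy}hexadecanoate bromide F6, and NaHCO3 then gives ylide 13, which closes to 14 as in step 7.

Step 6. The betaine may lose CO2 during neutralisation or concentration, or the secondary α-bromo acid may quaternise incompletely because of halophilic attack by the phosphine. The fallback replaces the ylide by a phosphonate carbanion, sets out from 7 and returns at 14.
- The cesium salt of commercial 2-(diethoxyphosphoryl)propanoic acid (Cs2CO3, MeCN, 0 °C → rt) opens the oxirane of 7 to tert-butyl (3R)-16-acetoxy-3-{[2-(diethoxyphosphoryl)propanoyl]oxy}-2-oxohexadecanoate F7 (not isolated).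
- Once 7 is consumed, iPr2NEt/LiCl (Masamune–Roush conditions) should close the ring by intramolecular Horner–Wadsworth–Emmons olefination to 14.
- The base regime is stronger than in step 7, so the enantiomeric purity of 14 would have to be checked.

Step 4. Facial discrimination may be insufficient, or uncatalysed reduction of the very electrophilic ketone may compete, either of which lowers the enantiomeric purity. The fallback replaces asymmetric induction by kinetic resolution, sets out from 5 and returns at 6.
- Ketone 5 is reduced without a catalyst (BH3·SMe2, THF, 0 °C) to racemic tert-butyl 16-acetoxy-2,2-dichloro-3-hydroxyhexadecanoate F8.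
- Lipase-catalysed transesterification (Burkholderia cepacia lipase, vinyl acetate, MTBE, 30 °C) is expected, by the empirical preference for secondary alcohols with CCl2CO2tBu as the large group, to acylate the (R)-alcohol to tert-butyl (3R)-3,16-diacetoxy-2,2-dichlorohexadecanoate F9.
- The unreacted (S)-alcohol 6 is separated by chromatography; the sense of the enzyme's preference would have to be confirmed.

**Further compounds**
F1 | step 7 | 14-hydroxytetradecyl acetate | CC(=O)OCCCCCCCCCCCCCCO
F2 | step 7 | 14-oxotetradecyl acetate | CC(=O)OCCCCCCCCCCCCCC=O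
F3 | step 7 | tert-butyl (3R)-16-acetoxy-2-diazo-3-hydroxyhexadecanoate | CC(=O)OCCCCCCCCCCCCC[C@@H](O)C(=[N+]=[N-])C(=O)OC(C)(C)C
F4 | step 7 | tert-butyl (3R)-16-acetoxy-3-[(2-bromopropanoyl)oxy]-2-diazohexadecanoate | CC(=O)OCCCCCCCCCCCCC[C@@H](OC(=O)C(C)Br)C(=[N+]=[N-])C(=O)OC(C)(C)C
F5 | step 7 | tert-butyl (3R)-16-acetoxy-3-[(2-bromopropanoyl)oxy]-2-oxohexadecanoate | CC(=O)OCCCCCCCCCCCCC[C@@H](OC(=O)C(C)Br)C(=O)C(=O)OC(C)(C)C
F6 | step 7 | tert-butyl (3R)-16-acetoxy-2-oxo-3-{[2-(triphenylphosphonio)propanoyl]oxy}hexadecanoate bromide | CC(=O)OCCCCCCCCCCCCC[C@@H](OC(=O)C(C)[P+](c1ccccc1)(c1ccccc1)c1ccccc1)C(=O)C(=O)OC(C)(C)C.[Br-]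
F7 | step 6 | tert-butyl (3R)-16-acetoxy-3-{[2-(diethoxyphosphoryl)propanoyl]oxy}-2-oxohexadecanoate | CC(=O)OCCCCCCCCCCCCC[C@@H](OC(=O)C(C)P(=O)(OCC)OCC)C(=O)C(=O)OC(C)(C)C
F8 | step 4 | tert-butyl 16-acetoxy-2,2-dichloro-3-hydroxyhexadecanoate (racemic) | CC(=O)OCCCCCCCCCCCCCC(O)C(Cl)(Cl)C(=O)OC(C)(C)C
F9 | step 4 | tert-butyl (3R)-3,16-diacetoxy-2,2-dichlorohexadecanoate | CC(=O)OCCCCCCCCCCCCC[C@@H](OC(C)=O)C(Cl)(Cl)C(=O)OC(C)(C)C
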